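**Plan**
- Retrosynthesis: the C2–CH2 bond of the side chain is cut first, as the C2–C(sp) bond of an alkyne added to a 2-methylchromone. The chromone is then cut at O1–C2 and C2–C3 (acetophenone plus an acetate unit). The cyclohexene (C1' quaternary, C2' CH(CH3), C3'=C4') is cut at C1'–C2' and C5'–C6' (Diels–Alder).
- Enabling feature: the vinylogous ester O1–C2(CH3)=C3–C4=O of the pyranone ring. O-Silylation at the C4 oxygen turns the hetero ring into an aromatic benzopyrylium cation, and its C2 (next to O1, carrying CH3) accepts a copper acetylide, so the tertiary ether carbon arises from a flat precursor.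
- Helpers: the C4 oxygen activates C2, later directs cleavage of the peri C5 methyl ether, and finally leaves as water to give C3=C4. The C≡C of the linker is reduced to CH2CH2.
- Forward order: cyclohexene ring by Diels–Alder, its formyl and benzyloxymethyl arms converted into CH3 and C≡CH; pyranone ring by Claisen condensation and cyclodehydration; fragment union; alkyne saturation, 5-O-demethylation, reduction and dehydration.
- Stereochemistry: C1' and C2' come from one catalytic enantioselective endo Diels–Alder reaction (formyl cis to the C2' methyl, then reduced to CH3, which gives the cis-dimethyl pattern). C2 comes from the chiral copper catalyst in the fragment union.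

Key step: step 11

Assumption: the catalyst antipode named in step 6 is the one expected from the accepted transition-state model to give the configurations drawn, and the ligand in step 11 is used as the enantiomer that delivers the drawn C2 configuration; the drawn structures, not the catalyst labels, define the route.

Assumption: diene 9 is taken as the pure (E)-isomer; if only an E/Z mixture is supplied, the (Z)-isomer cannot easily reach the s-cis conformation, should not take part in the cycloaddition and would leave with the volatiles.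

**Step 1**
Reactants: 1 1-(6-hydroxy-2,3,4-trimethoxyphenyl)ethan-1-one
Product: 2 1-(3-bromo-2-hydroxy-4,5,6-trimethoxyphenyl)ethan-1-one
Conditions: NBS (1.05 equiv), MeCN, 0 °C to rt
Reagents that add atoms: N-bromosuccinimide, O=C1CCC(=O)N1Br
Why: Electrophilic aromatic bromination should take place at the only unsubstituted ring carbon, which is ortho to the phenol and ortho/para to methoxy groups, much faster than at the acetyl group.

**Step 2**
Reactants: 2 1-(3-bromo-2-hydroxy-4,5,6-trimethoxyphenyl)ethan-1-one
Product: 3 1-(2-hydroxy-3,4,5,6-tetramethoxyphenyl)ethan-1-one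
Conditions: NaOMe (excess), CuBr (10 mol%), MeOH/DMF, 110 °C; then aq. HCl
Reagents that add atoms: sodium methoxide, C[O-].[Na+]
Why: Ullmann-type copper-catalysed methoxylation of an ortho-bromophenoxide (the reaction type that converts 5-bromovanillin into syringaldehyde) should replace bromide by methoxide while the hydrogen-bonded ketone stays intact.

**Step 3**
Reactants: 3 1-(2-hydroxy-3,4,5,6-tetramethoxyphenyl)ethan-1-one
Product: 5 5,6,7,8-tetramethoxy-2-methyl-4H-chromen-4-one, via diketone 4 (not isolated)
Conditions: NaH (4 equiv), EtOAc, THF, reflux; then AcOH, conc. H2SO4 (cat.), 60 °C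
Reagents that add atoms: ethyl acetate, CCOC(C)=O
Why: Crossed Claisen condensation of the acetophenone enolate with ethyl acetate gives the 1,3-diketone, and acid-catalysed cyclodehydration through the phenol oxygen (the classical 2-methylchromone synthesis) closes the pyranone ring.

**Step 4**
Reactants: 6 2-methylidenepropane-1,3-diol
Product: 7 2-[(benzyloxy)methyl]prop-2-en-1-ol
Conditions: NaH (1.0 equiv), BnBr (1.0 equiv), Bu4NI (cat.), THF, 0 °C to rt
Reagents that add atoms: benzyl bromide, BrCc1ccccc1
Why: Williamson etherification of the symmetrical diol with one equivalent of base should give mainly the mono-benzyl ether, which is easily separated from diol and bis-ether.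

**Step 5**
Reactants: 7 2-[(benzyloxy)methyl]prop-2-en-1-ol
Product: 8 2-[(benzyloxy)methyl]prop-2-enal
Conditions: MnO2 (excess), CH2Cl2, rt
Reagents that add atoms: none
Why: MnO2 oxidises the primary allylic alcohol selectively to the 2-substituted acrolein without over-oxidation and without touching the benzyl ether.

**Step 6**
Reactants: 8 2-[(benzyloxy)methyl]prop-2-enal; 9 (3E)-3-methylpenta-1,3-diene
Product: 10 (1S,2R)-1-[(benzyloxy)methyl]-2,3-dimethylcyclohex-3-ene-1-carbaldehyde (formyl cis to the C2 methyl)
Conditions: (S)-1-(2-methylphenyl)-3,3-diphenyltetrahydro-1H,3H-pyrrolo[1,2-c][1,3,2]oxazaborole (C24H24BNO, (S)-o-tolyl-CBS oxazaborolidine, 20 mol%), HNTf2 (18 mol%), CH2Cl2, −78 °C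
Reagents that add atoms: none
Why: Catalytic enantioselective Diels–Alder reaction of a 2-substituted acrolein on a cationic oxazaborolidine: the terminal methyl of the (E)-diene directs "ortho" bond formation to the substituted dienophile carbon, the formyl group sits endo and so ends cis to the C2 methyl, and the catalyst shields one face of the boron-bound s-trans enal (formyl C–H···O model), which sets both stereocentres at once.

**Step 7**
Reactants: 10 (1S,2R)-1-[(benzyloxy)methyl]-2,3-dimethylcyclohex-3-ene-1-carbaldehyde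
Product: 12 ({[(1R,2R)-1,2,3-trimethylcyclohex-3-en-1-yl]methoxy}methyl)benzene, via hydrazone 11 (not isolated)
Conditions: N2H4·H2O, KOH, diethylene glycol, 130 °C; then 200 °C with removal of water
Reagents that add atoms: none
Why: Wolff–Kishner reduction (Huang-Minlon procedure) turns the formyl group, which the endo cycloaddition placed cis to the ring methyl, into the quaternary methyl group; the aldehyde has no α-hydrogen, so nothing can epimerise, and the benzyl ether is stable to base.

**Step 8**
Reactants: 12 ({[(1R,2R)-1,2,3-trimethylcyclohex-3-en-1-yl]methoxy}methyl)benzene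
Product: 13 [(1R,2R)-1,2,3-trimethylcyclohex-3-en-1-yl]methanol
Conditions: Li, NH3(l)/THF, −78 °C; NH4Cl
Reagents that add atoms: none
Why: Dissolving-metal cleavage of the benzyl ether is fast at −78 °C, and an isolated trisubstituted alkene is not reduced under these conditions.

**Step 9**
Reactants: 13 [(1R,2R)-1,2,3-trimethylcyclohex-3-en-1-yl]methanol
Product: 14 (1R,2R)-1,2,3-trimethylcyclohex-3-ene-1-carbaldehyde
Conditions: Dess–Martin periodinane, NaHCO3, CH2Cl2, 0 °C to rt
Reagents that add atoms: none
Why: Dess–Martin oxidation of the neopentyl primary alcohol stops at the aldehyde, which has no α-hydrogen and cannot epimerise.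

**Step 10**
Reactants: 14 (1R,2R)-1,2,3-trimethylcyclohex-3-ene-1-carbaldehyde
Product: 15 (5R,6R)-5-ethynyl-1,5,6-trimethylcyclohex-1-ene
Conditions: dimethyl (1-diazo-2-oxopropyl)phosphonate, K2CO3, MeOH, 0 °C to rt
Reagents that add atoms: dimethyl (1-diazo-2-oxopropyl)phosphonate (Ohira–Bestmann reagent), COP(=O)(OC)C(=[N+]=[N-])C(C)=O
Why: Seyferth–Gilbert homologation with the Ohira–Bestmann reagent converts the non-enolisable aldehyde into the terminal alkyne under mild base and leaves both stereocentres untouched.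

**Step 11**
Reactants: 5 5,6,7,8-tetramethoxy-2-methyl-4H-chromen-4-one; 15 (5R,6R)-5-ethynyl-1,5,6-trimethylcyclohex-1-ene
Product: 18 (2S)-5,6,7,8-tetramethoxy-2-methyl-2-{[(1R,2R)-1,2,3-trimethylcyclohex-3-en-1-yl]ethynyl}-2,3-dihydro-4H-chromen-4-one, via benzopyrylium triflate 16 (not isolated), via silyl enol ether 17 (not isolated)
Conditions: TBSOTf (1.2 equiv), 1,2-dichloroethane, 60 °C, 1 h; then 15, CuI (10 mol%), 2,2'-(propane-2,2-diyl)bis(4-phenyl-4,5-dihydro-1,3-oxazole) (Ph-BOX, 12 mol%, one enantiomer, chosen to give 18), iPr2NEt, toluene, −78 °C; then 2 M HCl, THF, rt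
Reagents that add atoms: none
Why: O-Silylation of the C4 carbonyl of the vinylogous ester O1–C2=C3–C4=O aromatises the pyranone ring to the 4-silyloxy-1-benzopyrylium triflate 16; CuI and the amine convert 15 into a chiral bis(oxazoline) copper acetylide, which adds to C2 to give silyl enol ether 17, and acid hydrolysis gives the chromanone. The closest known reaction type is the copper bis(oxazoline)-catalysed enantioselective alkynylation of 4-silyloxybenzopyrylium ions from 2-substituted chromones, which forms tertiary ether centres. No ring is closed: the hetero ring is already in place, and the step joins the two fragments at the C2–C(sp) bond. The new stereocentre C2 is set by the chiral ligand on copper, which selects one face of the planar cation; the stereocentres of 15 lie beyond the linear alkyne, so catalyst control should dominate. The step needs attack at C2 and not at C4, and addition must outrun loss of a proton from the C2 methyl group: C4 carries the bulky silyloxy group next to the peri C5 methoxy group, and the deprotonation is reversible, so the cation is regenerated and drained through C2 addition.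

**Step 12**
Reactants: 18 (2S)-5,6,7,8-tetramethoxy-2-methyl-2-{[(1R,2R)-1,2,3-trimethylcyclohex-3-en-1-yl]ethynyl}-2,3-dihydro-4H-chromen-4-one
Product: 19 (2R)-5,6,7,8-tetramethoxy-2-methyl-2-{2-[(1S,2S)-1,2,3-trimethylcyclohex-3-en-1-yl]ethyl}-2,3-dihydro-4H-chromen-4-one
Conditions: KO2C–N=N–CO2K (excess, in portions), AcOH, MeOH/CH2Cl2, rt
Reagents that add atoms: none
Why: Diimide reduction: concerted syn transfer of hydrogen to the alkyne and to the strained cis-alkene that follows is far faster than to a trisubstituted alkene, so the cyclohexene should survive, and no metal surface is present that could cleave the propargylic/allylic aryl ether or shift the ring double bond.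

**Step 13**
Reactants: 19 (2R)-5,6,7,8-tetramethoxy-2-methyl-2-{2-[(1S,2S)-1,2,3-trimethylcyclohex-3-en-1-yl]ethyl}-2,3-dihydro-4H-chromen-4-one
Product: 20 (2R)-5-hydroxy-6,7,8-trimethoxy-2-methyl-2-{2-[(1S,2S)-1,2,3-trimethylcyclohex-3-en-1-yl]ethyl}-2,3-dihydro-4H-chromen-4-one
Conditions: BCl3 (1.5 equiv), CH2Cl2, −78 to −20 °C; MeOH, aq. NaHCO3
Reagents that add atoms: none
Why: Chelation-controlled ether cleavage: boron binds the C4 carbonyl and the peri C5 methoxy oxygen in a six-membered chelate and chloride removes only that methyl group (the standard selective 5-O-demethylation of 5-methoxychromanones and flavones), while the low temperature protects the alkene and the tertiary ether.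

**Step 14**
Reactants: 20 (2R)-5-hydroxy-6,7,8-trimethoxy-2-methyl-2-{2-[(1S,2S)-1,2,3-trimethylcyclohex-3-en-1-yl]ethyl}-2,3-dihydro-4H-chromen-4-one
Product: 22 (2R)-6,7,8-trimethoxy-2-methyl-2-{2-[(1S,2S)-1,2,3-trimethylcyclohex-3-en-1-yl]ethyl}-2H-chromen-5-ol, via chroman-4-ol 21 (not isolated)
Conditions: NaBH4, CeCl3·7H2O, MeOH/THF, −20 to 0 °C; aqueous work-up; then PPTS (cat.), toluene, 50 °C
Reagents that add atoms: none
Why: Luche reduction gives the benzylic chroman-4-ol without the basic conditions that could open the chromanone by retro-oxa-Michael reaction, and mild acid ionises this very electron-rich ortho-hydroxybenzylic alcohol, which loses a C3 proton to give the C3=C4 double bond without involving C2.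

**Compound list**
1 | 1-(6-hydroxy-2,3,4-trimethoxyphenyl)ethan-1-one | CC(=O)c1c(O)cc(OC)c(OC)c1OC | starting material
2 | 1-(3-bromo-2-hydroxy-4,5,6-trimethoxyphenyl)ethan-1-one | CC(=O)c1c(O)c(Br)c(OC)c(OC)c1OC | intermediate
3 | 1-(2-hydroxy-3,4,5,6-tetramethoxyphenyl)ethan-1-one | CC(=O)c1c(O)c(OC)c(OC)c(OC)c1OC | intermediate
4 | 1-(2-hydroxy-3,4,5,6-tetramethoxyphenyl)butane-1,3-dione | CC(=O)CC(=O)c1c(O)c(OC)c(OC)c(OC)c1OC | intermediate
5 | 5,6,7,8-tetramethoxy-2-methyl-4H-chromen-4-one | Cc1cc(=O)c2c(OC)c(OC)c(OC)c(OC)c2o1 | intermediate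
6 | 2-methylidenepropane-1,3-diol | C=C(CO)CO | starting material
7 | 2-[(benzyloxy)methyl]prop-2-en-1-ol | C=C(CO)COCc1ccccc1 | intermediate
8 | 2-[(benzyloxy)methyl]prop-2-enal | C=C(C=O)COCc1ccccc1 | intermediate
9 | (3E)-3-methylpenta-1,3-diene | C=C/C(C)=C/C | starting material
10 | (1S,2R)-1-[(benzyloxy)methyl]-2,3-dimethylcyclohex-3-ene-1-carbaldehyde (formyl cis to the C2 methyl) | c1ccccc1COC[C@]1(C=O)CCC=C(C)[C@H]1C | intermediate
11 | hydrazone of 10 (ring configuration as in 10) | c1ccccc1COC[C@]1(C=NN)CCC=C(C)[C@H]1C | intermediate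
12 | ({[(1R,2R)-1,2,3-trimethylcyclohex-3-en-1-yl]methoxy}methyl)benzene (C1 and C2 methyls cis) | c1ccccc1COC[C@]1(C)CCC=C(C)[C@H]1C | intermediate
13 | [(1R,2R)-1,2,3-trimethylcyclohex-3-en-1-yl]methanol | OC[C@]1(C)CCC=C(C)[C@H]1C | intermediate
14 | (1R,2R)-1,2,3-trimethylcyclohex-3-ene-1-carbaldehyde | O=C[C@]1(C)CCC=C(C)[C@H]1C | intermediate
15 | (5R,6R)-5-ethynyl-1,5,6-trimethylcyclohex-1-ene | C#C[C@]1(C)CCC=C(C)[C@H]1C | intermediate
16 | 4-[(tert-butyldimethylsilyl)oxy]-5,6,7,8-tetramethoxy-2-methylchromenylium trifluoromethanesulfonate | Cc1cc(O[Si](C)(C)C(C)(C)C)c2c(OC)c(OC)c(OC)c(OC)c2[o+]1.[O-]S(=O)(=O)C(F)(F)F | intermediate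
17 | (2S)-4-[(tert-butyldimethylsilyl)oxy]-5,6,7,8-tetramethoxy-2-methyl-2-{[(1R,2R)-1,2,3-trimethylcyclohex-3-en-1-yl]ethynyl}-2H-chromene | COc1c(OC)c2c(c(OC)c1OC)O[C@](C)(C#C[C@]1(C)CCC=C(C)[C@H]1C)C=C2O[Si](C)(C)C(C)(C)C | intermediate
18 | (2S)-5,6,7,8-tetramethoxy-2-methyl-2-{[(1R,2R)-1,2,3-trimethylcyclohex-3-en-1-yl]ethynyl}-2,3-dihydro-4H-chromen-4-one | COc1c(OC)c2c(c(OC)c1OC)O[C@](C)(C#C[C@]1(C)CCC=C(C)[C@H]1C)CC2=O | intermediate
19 | (2R)-5,6,7,8-tetramethoxy-2-methyl-2-{2-[(1S,2S)-1,2,3-trimethylcyclohex-3-en-1-yl]ethyl}-2,3-dihydro-4H-chromen-4-one | COc1c(OC)c2c(c(OC)c1OC)O[C@](C)(CC[C@]1(C)CCC=C(C)[C@H]1C)CC2=O | intermediate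
20 | (2R)-5-hydroxy-6,7,8-trimethoxy-2-methyl-2-{2-[(1S,2S)-1,2,3-trimethylcyclohex-3-en-1-yl]ethyl}-2,3-dihydro-4H-chromen-4-one | COc1c(O)c2c(c(OC)c1OC)O[C@](C)(CC[C@]1(C)CCC=C(C)[C@H]1C)CC2=O | intermediate
21 | (2R)-6,7,8-trimethoxy-2-methyl-2-{2-[(1S,2S)-1,2,3-trimethylcyclohex-3-en-1-yl]ethyl}-3,4-dihydro-2H-chromene-4,5-diol (both C4 epimers) | COc1c(O)c2c(c(OC)c1OC)O[C@](C)(CC[C@]1(C)CCC=C(C)[C@H]1C)CC2O | intermediate
22 | (2R)-6,7,8-trimethoxy-2-methyl-2-{2-[(1S,2S)-1,2,3-trimethylcyclohex-3-en-1-yl]ethyl}-2H-chromen-5-ol | COc1c(O)c2c(c(OC)c1OC)O[C@](C)(CC[C@]1(C)CCC=C(C)[C@H]1C)C=C2 | target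

**Step count**
Total: 14 steps. Longest linear sequence: 11 steps (steps 4 to 14); the chromone branch (steps 1 to 3) joins at step 11.

**Steps most likely to fail**

Step 11. The cation may be drained by deprotonation of its C2 methyl group, the hindered tertiary-propargylic copper acetylide may add too slowly, or facial control may erode if ligand and alkyne stereocentres are mismatched. The fallback sets out from 14 and 3 and returns at 19, bypassing 15 to 18. Horner–Wadsworth–Emmons olefination of 14 with dimethyl (2-oxopropyl)phosphonate (Ba(OH)2, THF/H2O) would give (3E)-4-[(1S,2R)-1,2,3-trimethylcyclohex-3-en-1-yl]but-3-en-2-one F1. Conjugate reduction with [(Ph3P)CuH]6 would give 4-[(1S,2S)-1,2,3-trimethylcyclohex-3-en-1-yl]butan-2-one F2. Kabbe condensation of F2 with 3 (pyrrolidine, toluene, reflux) would give 19 together with its C2 epimer, (2S)-5,6,7,8-tetramethoxy-2-methyl-2-{2-[(1S,2S)-1,2,3-trimethylcyclohex-3-en-1-yl]ethyl}-2,3-dihydro-4H-chromen-4-one F3. The two would be separated by preparative HPLC, and 19 continues with step 13.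

Step 6. Enantiofacial or endo/exo discrimination may be insufficient if the benzyloxymethyl arm perturbs the aldehyde–boron complex. The fallback sets out from 8 and 9 and returns at 10. Cycloaddition promoted by Me2AlCl (CH2Cl2, −78 °C) should keep the regio- and endo-selectivity and give racemic 10, that is 10 together with its enantiomer (1R,2S)-1-[(benzyloxy)methyl]-2,3-dimethylcyclohex-3-ene-1-carbaldehyde F4. Condensation of the racemate with (1R,2R)-N,N'-dimethyl-1,2-diphenylethane-1,2-diamine (molecular sieves, Et2O) would give two diastereomeric aminals: the (4R,5R)-1,3-dimethyl-4,5-diphenylimidazolidine derived from 10 F5 and the one derived from the enantiomer F6. After chromatographic separation, hydrolysis of F5 with dilute aqueous HCl returns 10.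

Step 12. The reduction may stall at the hindered cis-alkene, or the large excess of diimide may slowly attack the ring alkene. The fallback sets out from 18 and returns at 19. Semi-hydrogenation over Lindlar catalyst (Pd/CaCO3 poisoned with Pb(OAc)2, quinoline, H2, EtOAc) would give (2S)-5,6,7,8-tetramethoxy-2-methyl-2-{(Z)-2-[(1S,2R)-1,2,3-trimethylcyclohex-3-en-1-yl]ethenyl}-2,3-dihydro-4H-chromen-4-one F7. Homogeneous hydrogenation of this disubstituted alkene with RhCl(PPh3)3 (H2, benzene/EtOH), a catalyst that leaves trisubstituted alkenes untouched, would then give 19.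

**Further compounds**
F1 | step 11 | (3E)-4-[(1S,2R)-1,2,3-trimethylcyclohex-3-en-1-yl]but-3-en-2-one | CC(=O)/C=C/[C@]1(C)CCC=C(C)[C@H]1C
F2 | step 11 | 4-[(1S,2S)-1,2,3-trimethylcyclohex-3-en-1-yl]butan-2-one | CC(=O)CC[C@]1(C)CCC=C(C)[C@H]1C
F3 | step 11 | (2S)-5,6,7,8-tetramethoxy-2-methyl-2-{2-[(1S,2S)-1,2,3-trimethylcyclohex-3-en-1-yl]ethyl}-2,3-dihydro-4H-chromen-4-one | COc1c(OC)c2c(c(OC)c1OC)O[C@@](C)(CC[C@]1(C)CCC=C(C)[C@H]1C)CC2=O
F4 | step 6 | (1R,2S)-1-[(benzyloxy)methyl]-2,3-dimethylcyclohex-3-ene-1-carbaldehyde | c1ccccc1COC[C@@]1(C=O)CCC=C(C)[C@@H]1C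
F5 | step 6 | (4R,5R)-1,3-dimethyl-4,5-diphenylimidazolidine carrying at C2 the cyclohexenyl group of 10 | CN1[C@H](c2ccccc2)[C@@H](c2ccccc2)N(C)C1[C@@]3(COCc4ccccc4)CCC=C(C)[C@H]3C
F6 | step 6 | (4R,5R)-1,3-dimethyl-4,5-diphenylimidazolidine carrying at C2 the cyclohexenyl group of F4 | CN1[C@H](c2ccccc2)[C@@H](c2ccccc2)N(C)C1[C@]3(COCc4ccccc4)CCC=C(C)[C@@H]3C
F7 | step 12 | (2S)-5,6,7,8-tetramethoxy-2-methyl-2-{(Z)-2-[(1S,2R)-1,2,3-trimethylcyclohex-3-en-1-yl]ethenyl}-2,3-dihydro-4H-chromen-4-one | COc1c(OC)c2c(c(OC)c1OC)O[C@](C)(/C=C\[C@]1(C)CCC=C(C)[C@H]1C)CC2=O
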